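## The problem

Target **41** is an ester-linked dimer of two bicyclic monomers that are mirror images of each other. Each monomer has a cyclohexane ring A (C1, C2, C3, C4, C4a, C8a) trans-fused along C4a–C8a to a seven-membered unsaturated lactone ring B (C4a, C5, O6, C7, C8, C9, C8a). The C10 carboxyl on C8 of the (1R,4S,4aS,8aS) half acylates the C11 oxygen of the (1S,4R,4aR,8aR) half (primed locants). Because the halves are antipodes, both enantiomers of one intermediate are needed, and they must end up differentiated, one as acyl donor and one as alcohol.

Each half carries four contiguous stereocentres on ring A. The isopropyl group on C1, C11 on C4 and C5 on C4a lie on one face; the C4 oxygen and C9 on C8a lie on the other. C4a and C8a are epimerisable only towards the trans-diequatorial arrangement that is wanted, but the quaternary carbinol C4 cannot be corrected once made, so it must be set together with its neighbours in a rigid frame.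

Three features restrict the late chemistry:
- The C11 hydroxymethyl group is cis and 1,2 to the C5 carbonyl, so any acyclic C5 ester, and in principle ring B itself, can collapse to a five-membered lactone.
- The C4 hydroxyl is β to C5, which invites retro-aldol cleavage or elimination under base.
- Each ring B contains a 2-(acyloxymethyl)-2-enoate that accepts nucleophiles in the SN2′ sense and has an acidic γ-hydrogen at C8a.

The feature that makes the key step possible is that the isopropyl methine on C1 and C11 on C4 are cis across ring A and are both one-carbon stubs. They can be read as the two ends of a cleaved C=C bridge. Ring A is then one ring of a bicyclo[2.2.2]octene whose C4 bridgehead oxygen and bridge methyl come from an oxygenated cyclohexadiene, and whose C4a and C8a carbons (C5 syn to the bridge, C9 anti) come from an E dienophile adding endo.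

## Retrosynthesis

**41 ⇐ 40 ⇐ 38.** Only protecting groups are removed: the tert-butyl ester on C10′ (via trimethylsilyl ester **39**), then the two tertiary tert-butyldimethylsilyl ethers and the primary triethylsilyl ether. The free C11 hydroxyl next to the ring-B lactone is exposed in the last step only, under buffered fluoride. This asks that the tertiary silyl ethers come off without base.

**38 ⇐ 37 ⇐ 36.** The C8=C9 bond of the 1R half is cut (ring-closing metathesis), and the two isopropyl groups are traced to isopropenyl groups. The neighbouring cut, the C10–O–C11′ ester, would need activation of a hindered conjugated acid that carries its own allylic acyloxy leaving group, with a nucleophilic acylation catalyst. The metathesis cut avoids this and leaves an open-chain precursor with no ring strain. The forward reaction must join a vinyl group to a 1,1-disubstituted acrylate in a seven-membered ring.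

**36 ⇐ 16 + 33, and 33 ⇐ 30 + 31.** The O6–C7 bond is cut. The three carbons C7, C8 and C10 of the 1R half come from 2-(bromomethyl)acrylic acid **31**. It is first attached through its acid chloride **32** to the C11′ hydroxyl of the 1S-series alcohol **30**, so the inter-half ester is made from a small, unhindered acid. The 1R half then arrives as the carboxylate **34**, obtained by opening γ-lactone **16** with one equivalent of hydroxide. The carboxylate displaces the allylic bromide of **33**, and the C11 hydroxyl of **35** is silylated at once. The 1R half therefore never needs a protecting group on C10.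

**30 ⇐ 29 ⇐ 28 ⇐ 24 + 25.** Ring B of the 1S half is cut at C8=C9 and at O6–C7 in the same way. Lactone **24** is opened, the carboxylate **26** is alkylated with tert-butyl 2-(bromomethyl)acrylate **25**, the hydroxyl of **27** is silylated, **28** is cyclised to **29**, and the primary silyl ether is removed to give **30**. The tert-butyl ester on C10′ is the only carboxyl protecting group of the synthesis.

**16 (24) ⇐ 15 (23) ⇐ 13 (21) ⇐ 12 (20).** The vinyl group on C8a and the isopropenyl group on C1 are traced to one double methylenation of a keto aldehyde. The aldehyde comes from the C9 acid through its chloride **14** (**22**), and the acid from a benzyl ester. A benzyl rather than an ethyl ester is chosen so that C9 can be told apart from the lactone carbonyl by hydrogenolysis, without base or hydride. Throughout this stage the cis γ-lactone between C5 and C11 protects both groups. It is the arrangement these two groups adopt anyway.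

**12 (20) ⇐ 9 (17).** C11 and the acetyl carbon are reconnected as a trisubstituted alkene bridge. In the forward direction ozonolysis gives the C11 aldehyde and the C1 acetyl group. Reduction of the aldehyde alone lets the new alkoxide expel the oxazolidinone from C5, so the auxiliary leaves without a separate step and C5 is differentiated from C9. The step requires an aldehyde to be reduced beside a methyl ketone.

**9 (17) ⇐ 4 + 8.** The C4–C4a and C1–C8a bonds are cut (Diels–Alder). This single step makes ring A and all four stereocentres from two achiral compounds, and either antipode is available by choosing the ligand antipode. A tert-butyldimethylsilyl group is used on the diene oxygen because it must later be removed from a tertiary centre.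

**4 ⇐ 3 ⇐ 2 ⇐ 1, and 8 ⇐ 5 + 6.** Diene **4** is the silyl dienol ether of the β,γ-unsaturated ketone **3**, which is available from 3-methylanisole **1** by Birch reduction to **2** and mild hydrolysis. Enolisation of **3** towards the doubly activated methylene fixes the diene regiochemistry, which isomerisation of a 1,4-diene would not. Dienophile **8** is the N-acyl derivative of 2-oxazolidinone **6** with monobenzyl fumarate **5**, formed via the mixed anhydride **7**.

## Roads not taken

**Alternative 1:** The C4–C4a bond is cut by an Ireland–Claisen ring contraction. δ-Lactone **A1** (ring of C5, C4a, C8a, C1, C2 and oxygen, with a dioxolanylidene-methyl group on C2) would be converted into its silyl ketene acetal. The [3,3] shift through the boat enforced by the lactone forms C4a–C4, breaks O–C2 and gives cyclohexene acid **A2**.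
- Merits: C4 and C4a are set by chirality transfer. C5 arrives as a free acid while C9 is already a protected alcohol. This differentiation is better than in the chosen plan, which spends steps 7 to 9 on it. No ozonolysis is needed.
- Weak points: **A1** needs three contiguous stereocentres and a geometrically pure, acid-labile exocyclic enol ether that must survive enolisation and silylation. The rearrangement has to build a fully substituted, oxygen-bearing carbon at the enol-ether terminus. The C2=C3 alkene must be reduced afterwards. Each antipode of **A1** needs its own asymmetric sequence.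
- Comparison: the chosen plan sets against the better C5/C9 differentiation the formation of ring A and four stereocentres in one catalytic step from achiral materials, with the antipode selected by the ligand.

**Alternative 2:** The C4a–C8a bond is cut by a transannular allylic alkylation. Pd(PPh3)4 (zerovalent palladium) would ionise the C8a carbonate of the eleven-membered β-keto lactone **A3**, and the C4a enolate would attack C8a across the ring to give bicyclic β-keto lactone **A4**, closing rings A and B together.
- Merits: ring B and its enoate geometry are in place before the bicycle forms, so no late metathesis on sensitive material is needed. In ring-forming steps this road is shorter than the chosen one.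
- Weak points: **A3** needs a macrocyclisation of its own. The trans fusion and the C8a/C1 relationship rest on the conformation of the macrocycle, and attack at C8 or through oxygen competes. **A4** still lacks C11 and the C4 carbinol: a hydroxymethyl equivalent must add to the ketone of an acidic β-keto lactone, cis to C5, where enolisation and retro-Claisen cleavage compete.
- Comparison: the chosen plan sets against the shorter ring construction the C4 oxygen and C11 delivered by the cycloaddition with their configuration fixed.

**Alternative 3:** O6 is inserted into the C5–C7 bond of trans-decalone **A5** by a flavin-dependent Baeyer–Villiger monooxygenase with dioxygen and NADPH, giving monomer lactone **A6**.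
- Merits: **A5** is a carbocycle open to established annulation chemistry. The lactone appears last in one step, with no lactone opening, alkylation and metathesis (steps 15, 16, 19 and 20). On that count it is better than the chosen plan.
- Weak points: the primary allylic C7 must migrate in preference to the more substituted C4a, against the usual chemical preference, so the outcome rests entirely on the enzyme. **A5** is a β,γ-unsaturated ketone with a doubly activated C7 methylene and is prone to conjugation. The enzyme would have to accept both antipodes of a bulky, highly substituted substrate, while an enzyme tuned to one enantiomer generally handles its mirror image poorly.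
- Comparison: the chosen plan sets against the one-step lactone formation equal access to both antipodes by ligand choice and independence from enzyme screening.

Key step: step 5

Conventions and assumptions:
- Ring-A locants of **41** are used for all intermediates (C5 on C4a, C9 on C8a, C11 on C4). In every intermediate the C1 substituent, C11 and C5 are on one face of ring A, and the C4 oxygen and C9 on the other.
- "1R series" means the absolute configuration that ends as (1R,4S,4aS,8aS) in **41**. "1S series" is its mirror image.
- Assumption: the facial sense of the bis(oxazoline)–copper catalyst follows the square-planar chelate model (the diene adds to the face of the s-cis imide remote from the nearer tert-butyl group). If it proved opposite, the two ligand antipodes would change places between steps 5 and 10.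
- Assumption: a ring-B lactone carrying a free cis hydroxymethyl group on C4 (as in **30** and **41**) is kinetically stable to translactonisation under neutral and weakly acidic conditions, as the structure of the target implies.

## Route

Step 1
Reactants: 1 3-methylanisole
Product: 2 1-methoxy-5-methylcyclohexa-1,4-diene
Conditions: Li, NH3(l), THF, tBuOH, −78 to −33 °C
Reagents that add atoms: none
Why: Birch reduction; the methoxy and methyl groups end up on the two remaining double bonds, giving the 2,5-dihydro arene.

Step 2
Reactants: 2 1-methoxy-5-methylcyclohexa-1,4-diene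
Product: 3 3-methylcyclohex-3-en-1-one
Conditions: oxalic acid (cat.), acetone/H2O, 20 °C
Reagents that add atoms: water, O
Why: Enol ether hydrolysis under weak acid; the ketone is released without moving the trisubstituted C=C bond into conjugation.

Step 3
Reactants: 3 3-methylcyclohex-3-en-1-one
Product: 4 tert-butyldimethyl[(3-methylcyclohexa-1,3-dien-1-yl)oxy]silane
Conditions: Et3N, TBSOTf, CH2Cl2, −78 to 0 °C
Reagents that add atoms: tert-butyldimethylsilyl trifluoromethanesulfonate, CC(C)(C)[Si](C)(C)OS(=O)(=O)C(F)(F)F
Why: Soft enolisation and O-silylation; the amine removes the doubly activated proton between the silylated carbonyl and the alkene, so the new enol double bond forms in conjugation with the existing one and the diene regiochemistry is fixed.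

Step 4
Reactants: 5 monobenzyl fumarate; 6 2-oxazolidinone
Product: 8 3-[(E)-3-(benzyloxycarbonyl)acryloyl]oxazolidin-2-one, via mixed pivalic anhydride 7 (not isolated)
Conditions: tBuCOCl, Et3N, THF, −20 °C; then 6, LiCl, 20 °C
Reagents that add atoms: none
Why: N-acylation of the oxazolidinone through a mixed anhydride with LiCl activation; attack occurs at the less hindered fumaroyl carbonyl and the E alkene is untouched.

Step 5
Reactants: 4 tert-butyldimethyl[(3-methylcyclohexa-1,3-dien-1-yl)oxy]silane; 8 3-[(E)-3-(benzyloxycarbonyl)acryloyl]oxazolidin-2-one
Product: 9 1R-series cycloadduct: benzyl 4-(tert-butyldimethylsilyloxy)-6-methyl-3-(2-oxooxazolidine-3-carbonyl)bicyclo[2.2.2]oct-5-ene-2-carboxylate (imide carbonyl syn to the alkene bridge; ester anti)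
Conditions: Cu(SbF6)2 with (S,S)-2,2′-isopropylidenebis(4-tert-butyl-2-oxazoline) (10 mol %; from CuCl2, ligand, AgSbF6), 4 Å molecular sieves, CH2Cl2, −78 to −40 °C
Reagents that add atoms: none
Why: Chelation of both imide carbonyls of 8 to the divalent copper centre lowers the LUMO of the C=C bond, and 4 adds in a concerted but asynchronous [4+2] cycloaddition in which C1–C8a is further advanced than C4–C4a (a stepwise vinylogous Mukaiyama–Michael addition followed by closure of the copper enolate onto the silyloxocarbenium carbon would end in the same bicycle). The closest known reaction type is the bis(oxazoline)–copper-catalysed Diels–Alder reaction of 3-acyloxazolidin-2-ones with cyclohexa-1,3-diene and with 1-oxygenated butadienes. Ring A is closed as one six-membered ring of a bicyclo[2.2.2]octene by this cycloaddition, its other four atoms being the ring carbons of 4. Regiochemistry is needed and is secured because the 1-silyloxy and 3-methyl groups both enlarge the HOMO coefficient at the unsubstituted diene terminus, which bonds to the imide β-carbon (C1–C8a) and leaves the oxygenated terminus to bond to the α-carbon (C4–C4a). C4 and C1 are bridgeheads fixed by suprafacial addition to the cyclic diene; C4a is set by the endo orientation of the chelated imide (C5 syn to the alkene bridge and hence cis to the future C11) together with the catalyst face; C8a follows from the E geometry of 8 (C9 trans to C5). Facial selectivity is needed and is expected from the square-planar chelate, in which the tert-butyl group nearer the s-cis enoyl unit blocks one face.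

Step 6
Reactants: 9 1R-series cycloadduct
Product: 12 1R-series keto lactone benzyl ester (cis γ-lactone C5(=O)–O–C11 across C4a/C4; 4-OTBS; 1-acetyl; 8a-CO2Bn), via keto aldehyde imide 10 (not isolated), via hydroxy imide 11 (not isolated)
Conditions: O3, CH2Cl2, −78 °C; PPh3, −78 to 0 °C; then EtOH, NaBH4, −78 °C; AcOH; Et3N, 20 °C
Reagents that add atoms: ozone, [O-][O+]=O
Why: Ozonolysis of the only alkene gives the C11 aldehyde and the C1 acetyl group; NaBH4 in ethanolic CH2Cl2 at −78 °C reduces aldehydes much faster than ketones. The primary alkoxide, cis to the imide on the adjacent carbon, then closes the five-membered lactone and releases the oxazolidinone (intramolecular acyl transfer). No stereocentre is touched; the cis relationship of C11 and C5 set in step 5 is what allows lactonisation.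

Step 7
Reactants: 12 1R-series keto lactone benzyl ester
Product: 13 1R-series keto lactone acid (as 12 with 8a-CO2H)
Conditions: H2 (1 atm), 10% Pd/C, EtOAc, 20 °C
Reagents that add atoms: none
Why: Hydrogenolysis of the benzyl ester; the ketone, lactone and silyl ether are inert, and no base touches the epimerisable centres.

Step 8
Reactants: 13 1R-series keto lactone acid
Product: 15 1R-series keto aldehyde lactone (as 12 with 8a-CHO), via acid chloride 14 (not isolated)
Conditions: (COCl)2, DMF (cat.), CH2Cl2, 0 °C; evaporate; LiAlH(OtBu)3, THF, −78 °C
Reagents that add atoms: none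
Why: Partial reduction of an acid chloride by the hindered alkoxyaluminium hydride; at −78 °C the acid chloride reacts far faster than the methyl ketone or the lactone, and the tetrahedral aluminate releases the aldehyde only on work-up.

Step 9
Reactants: 15 1R-series keto aldehyde lactone
Product: 16 1R-series diene lactone (as 12 with 1-isopropenyl and 8a-vinyl)
Conditions: Ph3PCH3Br, KN(SiMe3)2, THF, 0 °C; then 15, −78 to 20 °C
Reagents that add atoms: methylenetriphenylphosphorane, C=P(c1ccccc1)(c1ccccc1)c1ccccc1
Why: Double Wittig methylenation; the aldehyde reacts at −78 °C, before any aldol reaction with the γ-keto group, and the methyl ketone on warming, while the lactone is not attacked by the ylide at these temperatures. C8a and C1 already hold their more stable equatorial substituents, so transient enolisation cannot erode them.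

Step 10
Reactants: 4 tert-butyldimethyl[(3-methylcyclohexa-1,3-dien-1-yl)oxy]silane; 8 3-[(E)-3-(benzyloxycarbonyl)acryloyl]oxazolidin-2-one
Product: 17 1S-series cycloadduct (mirror image of 9)
Conditions: Cu(SbF6)2 with (R,R)-2,2′-isopropylidenebis(4-tert-butyl-2-oxazoline) (10 mol %; from CuCl2, ligand, AgSbF6), 4 Å molecular sieves, CH2Cl2, −78 to −40 °C
Reagents that add atoms: none
Why: The same endo, regioselective Diels–Alder reaction as step 5; the antipodal ligand exposes the opposite face of the chelated imide, so all four stereocentres are formed in the mirror-image sense.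

Step 11
Reactants: 17 1S-series cycloadduct
Product: 20 1S-series keto lactone benzyl ester (mirror image of 12), via keto aldehyde imide 18 (not isolated), via hydroxy imide 19 (not isolated)
Conditions: O3, CH2Cl2, −78 °C; PPh3, −78 to 0 °C; then EtOH, NaBH4, −78 °C; AcOH; Et3N, 20 °C
Reagents that add atoms: ozone, [O-][O+]=O
Why: Ozonolysis, aldehyde-selective borohydride reduction and lactonisation with loss of the oxazolidinone, as in step 6; no stereocentre is affected.

Step 12
Reactants: 20 1S-series keto lactone benzyl ester
Product: 21 1S-series keto lactone acid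
Conditions: H2 (1 atm), 10% Pd/C, EtOAc, 20 °C
Reagents that add atoms: none
Why: Hydrogenolysis of the benzyl ester under neutral conditions, as in step 7.

Step 13
Reactants: 21 1S-series keto lactone acid
Product: 23 1S-series keto aldehyde lactone, via acid chloride 22 (not isolated)
Conditions: (COCl)2, DMF (cat.), CH2Cl2, 0 °C; evaporate; LiAlH(OtBu)3, THF, −78 °C
Reagents that add atoms: none
Why: Acid chloride formation and partial hydride reduction to the aldehyde, chemoselective over ketone and lactone at −78 °C, as in step 8.

Step 14
Reactants: 23 1S-series keto aldehyde lactone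
Product: 24 1S-series diene lactone (mirror image of 16)
Conditions: Ph3PCH3Br, KN(SiMe3)2, THF, 0 °C; then 23, −78 to 20 °C
Reagents that add atoms: methylenetriphenylphosphorane, C=P(c1ccccc1)(c1ccccc1)c1ccccc1
Why: Double Wittig methylenation of aldehyde and methyl ketone, as in step 9.

Step 15
Reactants: 24 1S-series diene lactone; 25 tert-butyl 2-(bromomethyl)acrylate
Product: 28 1S-series metathesis precursor (C5 ester of tert-butyl 2-(hydroxymethyl)acrylate; 11-OTES; 4-OTBS; 1-isopropenyl; 8a-vinyl), via ammonium carboxylate 26 (not isolated), via hydroxy ester 27 (not isolated)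
Conditions: Bu4NOH (0.98 equiv, aq.), THF, 0 °C; toluene azeotrope; 25, DMF, 0 °C; aqueous work-up; TESOTf, 2,6-lutidine, CH2Cl2, −78 °C
Reagents that add atoms: tetrabutylammonium hydroxide, CCCC[N+](CCCC)(CCCC)CCCC.[OH-]; triethylsilyl trifluoromethanesulfonate, CC[Si](CC)(CC)OS(=O)(=O)C(F)(F)F
Why: Saponification of the γ-lactone, O-alkylation of the carboxylate by the allylic bromide (SN2 and SN2′ give the same ester) and silylation of the freed primary hydroxyl before it can re-lactonise. A slight deficit of hydroxide keeps the electrophile and the β-silyloxy ester away from free base; the hindered base and low temperature spare the tert-butyl ester during silylation.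

Step 16
Reactants: 28 1S-series metathesis precursor
Product: 29 1S-series bicyclic lactone (ring B closed; tert-butyl ester on C10; 11-OTES; 4-OTBS; 1-isopropenyl)
Conditions: second-generation Grubbs catalyst (H2IMes)(PCy3)Cl2Ru=CHPh (10 mol %), toluene (0.002 M), 80 °C
Reagents that add atoms: none
Why: Ring-closing metathesis between the vinyl group and the 1,1-disubstituted acrylate alkene; the trans-diequatorial arms on C4a and C8a favour the seven-membered ring. The ring forces C8a and C7 cis on C8=C9, which is the required enoate geometry, and the isopropenyl group has no partner within reach of a favourable ring size.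

Step 17
Reactants: 29 1S-series bicyclic lactone
Product: 30 1S-series alcohol (29 with free C11–OH)
Conditions: HF·pyridine, pyridine, THF, 0 °C
Reagents that add atoms: none
Why: Fluoride-mediated desilylation; a primary triethylsilyl ether is cleaved far faster than the hindered tertiary tert-butyldimethylsilyl ether, and the buffered, weakly acidic medium leaves both esters and the lactone intact.

Step 18
Reactants: 30 1S-series alcohol; 31 2-(bromomethyl)acrylic acid
Product: 33 1S-series 2-(bromomethyl)acrylate (30 acylated on O11), via acid chloride 32 (not isolated)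
Conditions: 31, (COCl)2, DMF (cat.), CH2Cl2, 0 °C; then 30, 2,6-di-tert-butyl-4-methylpyridine, CH2Cl2, −20 to 20 °C
Reagents that add atoms: none
Why: Acylation of the primary alcohol by an acid chloride; the non-nucleophilic pyridine base takes up HCl without quaternising on the allylic bromide or adding to the acrylate, which a nucleophilic acylation catalyst would do.

Step 19
Reactants: 16 1R-series diene lactone; 33 1S-series 2-(bromomethyl)acrylate
Product: 36 open-chain dimer (C5 carboxylate of the 1R half esterified with the allylic carbon of 33; 11-OTES; both 4-OTBS; both 1-isopropenyl), via ammonium carboxylate 34 (not isolated), via hydroxy diester 35 (not isolated)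
Conditions: 16, Bu4NOH (0.98 equiv, aq.), THF, 0 °C; toluene azeotrope; 33, DMF, 0 °C; aqueous work-up; TESOTf, 2,6-lutidine, CH2Cl2, −78 °C
Reagents that add atoms: tetrabutylammonium hydroxide, CCCC[N+](CCCC)(CCCC)CCCC.[OH-]; triethylsilyl trifluoromethanesulfonate, CC[Si](CC)(CC)OS(=O)(=O)C(F)(F)F
Why: The same lactone opening, carboxylate O-alkylation and silylation as step 15, here joining the two antipodal halves; the ammonium carboxylate is a far better nucleophile than the neutral neopentyl hydroxyl, and no free hydroxide meets the lactone and esters of 33.

Step 20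
Reactants: 36 open-chain dimer
Product: 37 protected dimer with both rings B closed (isopropenyl on C1 and C1′)
Conditions: second-generation Grubbs catalyst (H2IMes)(PCy3)Cl2Ru=CHPh (10 mol %), toluene (0.002 M), 80 °C
Reagents that add atoms: none
Why: Ring-closing metathesis of the vinyl group of the 1R half with the linker acrylate, as in step 16; the trisubstituted conjugated alkene and the isopropenyl groups are spectators, and the ring again fixes the enoate geometry.

Step 21
Reactants: 37 protected dimer with both rings B closed
Product: 38 protected dimer with isopropyl groups on C1 and C1′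
Conditions: H2 (1 atm), RhCl(PPh3)3 (15 mol %), benzene, 20 °C
Reagents that add atoms: none
Why: Homogeneous hydrogenation that discriminates by substitution; the two 1,1-disubstituted isopropenyl groups are reduced while the trisubstituted, ester-conjugated ring alkenes are not. No stereocentre is created.

Step 22
Reactants: 38 protected dimer with isopropyl groups
Product: 40 C10′ carboxylic acid (silyl ethers retained), via trimethylsilyl ester 39 (not isolated)
Conditions: TMSOTf, 2,6-lutidine, CH2Cl2, 0 to 20 °C; then pH 5 buffer
Reagents that add atoms: none
Why: Silyl-triflate-mediated cleavage of the tert-butyl ester (loss of 2-methylpropene) under buffered, non-protic conditions; the silyl ethers and lactones are kept, and the silyl ester hydrolyses on work-up.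

Step 23
Reactants: 40 C10′ carboxylic acid
Product: 41 target compound CNP0340505.1
Conditions: HF·pyridine, pyridine, THF, 0 to 20 °C
Reagents that add atoms: none
Why: Global fluoride desilylation of one primary and two tertiary silyl ethers under buffered, weakly acidic conditions, which avoids alkoxide formation at C4 and C11 and therefore retro-aldol cleavage and translactonisation.

## Compound list

1 | 3-methylanisole | COc1cccc(C)c1 | starting material
2 | 1-methoxy-5-methylcyclohexa-1,4-diene | COC1=CCC=C(C)C1 | intermediate
3 | 3-methylcyclohex-3-en-1-one | O=C1CC(C)=CCC1 | intermediate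
4 | tert-butyldimethyl[(3-methylcyclohexa-1,3-dien-1-yl)oxy]silane | CC1=CCCC(O[Si](C)(C)C(C)(C)C)=C1 | intermediate
5 | monobenzyl fumarate | O=C(O)/C=C/C(=O)OCc1ccccc1 | starting material
6 | 2-oxazolidinone | O=C1NCCO1 | starting material
7 | mixed pivalic anhydride of 5 (not isolated) | CC(C)(C)C(=O)OC(=O)/C=C/C(=O)OCc1ccccc1 | intermediate
8 | 3-[(E)-3-(benzyloxycarbonyl)acryloyl]oxazolidin-2-one | O=C(/C=C/C(=O)OCc1ccccc1)N1CCOC1=O | intermediate
9 | 1R-series cycloadduct | CC(C)(C)[Si](C)(C)O[C@]12CC[C@H](C(C)=C1)[C@@H](C(=O)OCc3ccccc3)[C@@H]2C(=O)N4CCOC4=O | intermediate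
10 | 1R-series keto aldehyde imide (not isolated) | CC(C)(C)[Si](C)(C)O[C@@]1(C=O)CC[C@H](C(C)=O)[C@@H](C(=O)OCc2ccccc2)[C@@H]1C(=O)N3CCOC3=O | intermediate
11 | 1R-series hydroxy imide (not isolated) | CC(C)(C)[Si](C)(C)O[C@@]1(CO)CC[C@H](C(C)=O)[C@@H](C(=O)OCc2ccccc2)[C@@H]1C(=O)N3CCOC3=O | intermediate
12 | 1R-series keto lactone benzyl ester | CC(C)(C)[Si](C)(C)O[C@@]12CC[C@H](C(C)=O)[C@@H](C(=O)OCc3ccccc3)[C@@H]1C(=O)OC2 | intermediate
13 | 1R-series keto lactone acid | CC(C)(C)[Si](C)(C)O[C@@]12CC[C@H](C(C)=O)[C@@H](C(=O)O)[C@@H]1C(=O)OC2 | intermediate
14 | 1R-series acid chloride (not isolated) | CC(C)(C)[Si](C)(C)O[C@@]12CC[C@H](C(C)=O)[C@@H](C(=O)Cl)[C@@H]1C(=O)OC2 | intermediate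
15 | 1R-series keto aldehyde lactone | CC(C)(C)[Si](C)(C)O[C@@]12CC[C@H](C(C)=O)[C@@H](C=O)[C@@H]1C(=O)OC2 | intermediate
16 | 1R-series diene lactone | CC(C)(C)[Si](C)(C)O[C@@]12CC[C@H](C(C)=C)[C@@H](C=C)[C@@H]1C(=O)OC2 | intermediate
17 | 1S-series cycloadduct | CC(C)(C)[Si](C)(C)O[C@@]12CC[C@@H](C(C)=C1)[C@H](C(=O)OCc3ccccc3)[C@H]2C(=O)N4CCOC4=O | intermediate
18 | 1S-series keto aldehyde imide (not isolated) | CC(C)(C)[Si](C)(C)O[C@]1(C=O)CC[C@@H](C(C)=O)[C@H](C(=O)OCc2ccccc2)[C@H]1C(=O)N3CCOC3=O | intermediate
19 | 1S-series hydroxy imide (not isolated) | CC(C)(C)[Si](C)(C)O[C@]1(CO)CC[C@@H](C(C)=O)[C@H](C(=O)OCc2ccccc2)[C@H]1C(=O)N3CCOC3=O | intermediate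
20 | 1S-series keto lactone benzyl ester | CC(C)(C)[Si](C)(C)O[C@]12CC[C@@H](C(C)=O)[C@H](C(=O)OCc3ccccc3)[C@H]1C(=O)OC2 | intermediate
21 | 1S-series keto lactone acid | CC(C)(C)[Si](C)(C)O[C@]12CC[C@@H](C(C)=O)[C@H](C(=O)O)[C@H]1C(=O)OC2 | intermediate
22 | 1S-series acid chloride (not isolated) | CC(C)(C)[Si](C)(C)O[C@]12CC[C@@H](C(C)=O)[C@H](C(=O)Cl)[C@H]1C(=O)OC2 | intermediate
23 | 1S-series keto aldehyde lactone | CC(C)(C)[Si](C)(C)O[C@]12CC[C@@H](C(C)=O)[C@H](C=O)[C@H]1C(=O)OC2 | intermediate
24 | 1S-series diene lactone | CC(C)(C)[Si](C)(C)O[C@]12CC[C@@H](C(C)=C)[C@H](C=C)[C@H]1C(=O)OC2 | intermediate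
25 | tert-butyl 2-(bromomethyl)acrylate | C=C(CBr)C(=O)OC(C)(C)C | starting material
26 | 1S-series tetrabutylammonium carboxylate (not isolated) | CC(C)(C)[Si](C)(C)O[C@]1(CO)CC[C@@H](C(C)=C)[C@H](C=C)[C@H]1C(=O)[O-].CCCC[N+](CCCC)(CCCC)CCCC | intermediate
27 | 1S-series hydroxy ester (not isolated) | CC(C)(C)[Si](C)(C)O[C@]1(CO)CC[C@@H](C(C)=C)[C@H](C=C)[C@H]1C(=O)OCC(=C)C(=O)OC(C)(C)C | intermediate
28 | 1S-series metathesis precursor | CC(C)(C)[Si](C)(C)O[C@]1(CO[Si](CC)(CC)CC)CC[C@@H](C(C)=C)[C@H](C=C)[C@H]1C(=O)OCC(=C)C(=O)OC(C)(C)C | intermediate
29 | 1S-series bicyclic lactone | CC(C)(C)[Si](C)(C)O[C@]1(CO[Si](CC)(CC)CC)CC[C@@H](C(C)=C)[C@@H]2C=C(C(=O)OC(C)(C)C)COC(=O)[C@H]21 | intermediate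
30 | 1S-series alcohol | CC(C)(C)[Si](C)(C)O[C@]1(CO)CC[C@@H](C(C)=C)[C@@H]2C=C(C(=O)OC(C)(C)C)COC(=O)[C@H]21 | intermediate
31 | 2-(bromomethyl)acrylic acid | C=C(CBr)C(=O)O | starting material
32 | 2-(bromomethyl)acryloyl chloride (not isolated) | C=C(CBr)C(=O)Cl | intermediate
33 | 1S-series 2-(bromomethyl)acrylate | CC(C)(C)[Si](C)(C)O[C@]1(COC(=O)C(=C)CBr)CC[C@@H](C(C)=C)[C@@H]2C=C(C(=O)OC(C)(C)C)COC(=O)[C@H]21 | intermediate
34 | 1R-series tetrabutylammonium carboxylate (not isolated) | CC(C)(C)[Si](C)(C)O[C@@]1(CO)CC[C@H](C(C)=C)[C@@H](C=C)[C@@H]1C(=O)[O-].CCCC[N+](CCCC)(CCCC)CCCC | intermediate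
35 | hydroxy diester (not isolated) | CC(C)(C)[Si](C)(C)O[C@@]1(CO)CC[C@H](C(C)=C)[C@@H](C=C)[C@@H]1C(=O)OCC(=C)C(=O)OC[C@@]2(O[Si](C)(C)C(C)(C)C)CC[C@@H](C(C)=C)[C@@H]3C=C(C(=O)OC(C)(C)C)COC(=O)[C@H]32 | intermediate
36 | open-chain dimer | CC(C)(C)[Si](C)(C)O[C@@]1(CO[Si](CC)(CC)CC)CC[C@H](C(C)=C)[C@@H](C=C)[C@@H]1C(=O)OCC(=C)C(=O)OC[C@@]2(O[Si](C)(C)C(C)(C)C)CC[C@@H](C(C)=C)[C@@H]3C=C(C(=O)OC(C)(C)C)COC(=O)[C@H]32 | intermediate
37 | protected dimer, isopropenyl groups | C=C(C)[C@H]1CC[C@@](O[Si](C)(C)C(C)(C)C)(CO[Si](CC)(CC)CC)[C@H]2C(=O)OCC(C(=O)OC[C@@]3(O[Si](C)(C)C(C)(C)C)CC[C@@H](C(C)=C)[C@@H]4C=C(C(=O)OC(C)(C)C)COC(=O)[C@H]43)=C[C@H]12 | intermediate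
38 | protected dimer, isopropyl groups | CC(C)[C@H]1CC[C@@](O[Si](C)(C)C(C)(C)C)(CO[Si](CC)(CC)CC)[C@H]2C(=O)OCC(C(=O)OC[C@@]3(O[Si](C)(C)C(C)(C)C)CC[C@@H](C(C)C)[C@@H]4C=C(C(=O)OC(C)(C)C)COC(=O)[C@H]43)=C[C@H]12 | intermediate
39 | trimethylsilyl ester (not isolated) | CC(C)[C@H]1CC[C@@](O[Si](C)(C)C(C)(C)C)(CO[Si](CC)(CC)CC)[C@H]2C(=O)OCC(C(=O)OC[C@@]3(O[Si](C)(C)C(C)(C)C)CC[C@@H](C(C)C)[C@@H]4C=C(C(=O)O[Si](C)(C)C)COC(=O)[C@H]43)=C[C@H]12 | intermediate
40 | C10′ carboxylic acid, silyl ethers retained | CC(C)[C@H]1CC[C@@](O[Si](C)(C)C(C)(C)C)(CO[Si](CC)(CC)CC)[C@H]2C(=O)OCC(C(=O)OC[C@@]3(O[Si](C)(C)C(C)(C)C)CC[C@@H](C(C)C)[C@@H]4C=C(C(=O)O)COC(=O)[C@H]43)=C[C@H]12 | intermediate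
41 | CNP0340505.1 | CC(C)[C@H]1CC[C@@](O)(CO)[C@H]2C(=O)OCC(C(=O)OC[C@@]3(O)CC[C@@H](C(C)C)[C@@H]4C=C(C(=O)O)COC(=O)[C@H]43)=C[C@H]12 | target

## Step count and least certain steps

Total: 23 steps. Longest linear sequence: 17 steps (1–3, 10–18, 19–23).

**Step 5 (key step, and its mirror image step 10).** The Lewis acid may divert the reaction into a stepwise path that ends after the first C–C bond by silyl transfer. The silyloxy-bearing diene terminus may also crowd the chelate and lower endo and facial selectivity. Fallback: the cycloaddition is run without a chiral ligand, thermally in toluene or with an achiral chelating Lewis acid such as MgBr2·OEt2. The racemic adduct (9 together with 17) is taken through step 6, and the racemic lactone (12 together with 20) is separated by preparative chromatography on a chiral stationary phase. Both antipodes are consumed by the synthesis, so nothing is discarded. This sets out from 4 and 8 and returns at 12 and 20; it makes no new compound (F0).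

**Step 15 (the same operation recurs in step 19).** The freed C11 hydroxyl may re-lactonise onto the new allylic ester before it is silylated, or the neighbouring tertiary silyl group may migrate under the basic opening. Fallback: the hydroxyl is protected before any reactive ester exists. Carboxylate 26, made from 24 as before, is treated with TESCl and imidazole in DMF to give the bis(triethylsilyl) derivative F1. Aqueous methanol work-up cleaves only the silyl ester and gives the silyloxy acid F2. Cs2CO3 in DMF converts it into the caesium carboxylate F3, which is alkylated with 25. This sets out from 24 and returns at 28.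

**Step 16 (the same ring closure recurs in step 20 and stands or falls with it).** Metathesis onto the electron-poor 1,1-disubstituted alkene may be too slow, and the ester may resist the conformation needed for a seven-membered ring, so that dimerisation through the vinyl group takes over. Fallback: the ring is closed at a non-conjugated oxidation level and C10 is oxidised afterwards.
- Carboxylate 26 (from 24) is alkylated with 3-bromo-2-(bromomethyl)prop-1-ene to give the hydroxy bromo ester F4, which is silylated without isolation to the triethylsilyl ether F5.
- Ring-closing metathesis of F5 gives the ring-B allylic bromide F6.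
- Kornblum-type oxidation with N-methylmorpholine N-oxide gives the enal F7.
- NaClO2 with 2-methylbut-2-ene gives the acid F8.
- N,N-dimethylformamide di-tert-butyl acetal in toluene gives the tert-butyl ester.

This sets out from 24 and returns at 29.

**Step 6 (and step 11).** The hindered α-silyloxy aldehyde may not be reduced cleanly ahead of the methyl ketone, giving over-reduction. Fallback: both carbonyl groups are reduced deliberately. After ozonolysis of 9, NaBH4 at 0 °C gives the diol imide F9, which lactonises to the hydroxy lactone F10 (both carbinol epimers). Oxidation of the remaining secondary alcohol at once with Dess–Martin periodinane restores the ketone. This sets out from 9 and returns at 12.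

**Step 8 (and step 13).** Hydride delivery to the acid chloride may run on to the alcohol, or the γ-keto aldehyde may undergo aldol closure on work-up. Fallback: acid 13 is converted with ethanethiol, 1-ethyl-3-(3-dimethylaminopropyl)carbodiimide hydrochloride and DMAP into the S-ethyl thioester F11, which is reduced with Et3SiH and Pd/C in acetone (Fukuyama reduction). This sets out from 13 and returns at 15.

**Step 23.** The slow cleavage of the two tertiary silyl ethers exposes the free acid, the C11 hydroxyl and the lactone to the reagent for a long time, so translactonisation or incomplete deprotection may result. Fallback: the order of the last two operations is inverted. Compound 38 is desilylated first with HF·pyridine while C10′ is still the tert-butyl ester, giving the triol tert-butyl ester F12, and the ester is then cleaved by a short treatment with CF3CO2H in CH2Cl2 at 0 °C. This sets out from 38 and returns at 41.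

## Further compounds

F0 | step 5 | none | none
F1 | step 15 | 1S-series bis(triethylsilyl) derivative (C11 triethylsilyl ether and C5 triethylsilyl ester) | CC(C)(C)[Si](C)(C)O[C@]1(CO[Si](CC)(CC)CC)CC[C@@H](C(C)=C)[C@H](C=C)[C@H]1C(=O)O[Si](CC)(CC)CC
F2 | step 15 | 1S-series silyloxy acid | CC(C)(C)[Si](C)(C)O[C@]1(CO[Si](CC)(CC)CC)CC[C@@H](C(C)=C)[C@H](C=C)[C@H]1C(=O)O
F3 | step 15 | caesium carboxylate of the 1S-series silyloxy acid | CC(C)(C)[Si](C)(C)O[C@]1(CO[Si](CC)(CC)CC)CC[C@@H](C(C)=C)[C@H](C=C)[C@H]1C(=O)[O-].[Cs+]
F4 | step 16 | 1S-series hydroxy bromo ester (C5 ester of 2-(bromomethyl)prop-2-en-1-ol) | CC(C)(C)[Si](C)(C)O[C@]1(CO)CC[C@@H](C(C)=C)[C@H](C=C)[C@H]1C(=O)OCC(=C)CBr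
F5 | step 16 | triethylsilyl ether of the 1S-series hydroxy bromo ester | CC(C)(C)[Si](C)(C)O[C@]1(CO[Si](CC)(CC)CC)CC[C@@H](C(C)=C)[C@H](C=C)[C@H]1C(=O)OCC(=C)CBr
F6 | step 16 | 1S-series ring-B allylic bromide | CC(C)(C)[Si](C)(C)O[C@]1(CO[Si](CC)(CC)CC)CC[C@@H](C(C)=C)[C@@H]2C=C(CBr)COC(=O)[C@H]21
F7 | step 16 | 1S-series ring-B enal | CC(C)(C)[Si](C)(C)O[C@]1(CO[Si](CC)(CC)CC)CC[C@@H](C(C)=C)[C@@H]2C=C(C=O)COC(=O)[C@H]21
F8 | step 16 | 1S-series ring-B C10 acid | CC(C)(C)[Si](C)(C)O[C@]1(CO[Si](CC)(CC)CC)CC[C@@H](C(C)=C)[C@@H]2C=C(C(=O)O)COC(=O)[C@H]21
F9 | step 6 | 1R-series diol imide (both carbinol epimers) | CC(C)(C)[Si](C)(C)O[C@@]1(CO)CC[C@H](C(C)O)[C@@H](C(=O)OCc2ccccc2)[C@@H]1C(=O)N3CCOC3=O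
F10 | step 6 | 1R-series hydroxy lactone benzyl ester (both carbinol epimers) | CC(C)(C)[Si](C)(C)O[C@@]12CC[C@H](C(C)O)[C@@H](C(=O)OCc3ccccc3)[C@@H]1C(=O)OC2
F11 | step 8 | 1R-series S-ethyl thioester | CC(C)(C)[Si](C)(C)O[C@@]12CC[C@H](C(C)=O)[C@@H](C(=O)SCC)[C@@H]1C(=O)OC2
F12 | step 23 | triol tert-butyl ester | CC(C)[C@H]1CC[C@@](O)(CO)[C@H]2C(=O)OCC(C(=O)OC[C@@]3(O)CC[C@@H](C(C)C)[C@@H]4C=C(C(=O)OC(C)(C)C)COC(=O)[C@H]43)=C[C@H]12
A1 | alternative 1 | δ-lactone with a (2,2-dimethyl-1,3-dioxolan-4-ylidene)methyl group on C2 | O=C1C[C@H](CO[Si](C)(C)C(C)(C)C)[C@@H](C(C)C)[C@H](/C=C2/COC(C)(C)O2)O1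
A2 | alternative 1 | cyclohexene acid with C4 spiro-acetonide | CC(C)[C@H]1C=C[C@@]3(COC(C)(C)O3)[C@@H](C(=O)O)[C@@H]1CO[Si](C)(C)C(C)(C)C
A3 | alternative 2 | eleven-membered β-keto lactone with C8a methyl carbonate | CC(C)[C@H]1CCC(=O)CC(=O)OC/C(C(=O)OC(C)(C)C)=C\[C@H]1OC(=O)OC
A4 | alternative 2 | bicyclic β-keto lactone tert-butyl ester | CC(C)[C@H]1CCC(=O)[C@H]2C(=O)OCC(C(=O)OC(C)(C)C)=C[C@H]12
A5 | alternative 3 | trans-decalone with acetonide and allyl ester | CC(C)[C@H]1CC[C@@]3(COC(C)(C)O3)[C@H]2C(=O)CC(C(=O)OCC=C)=C[C@H]12
A6 | alternative 3 | monomer lactone with acetonide and allyl ester | CC(C)[C@H]1CC[C@@]3(COC(C)(C)O3)[C@H]2C(=O)OCC(C(=O)OCC=C)=C[C@H]12
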